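**Two runs.** Saturday's flask holds 15.0 times Monday's catalyst, and the question is what such a change does to the excess of left-handed product.

| setting | Monday's | Saturday's | red | green | violet | grey | blue |
|---|---|---|---|---|---|---|---|
| left-handed substrate | 0.50 M | 0.50 M | 0.50 M | 0.50 M | 0.50 M | 0.50 M | 0.50 M |
| right-handed substrate | 0.50 M | 0.50 M | 0.50 M | 0.50 M | 0.50 M | 0.50 M | 0.50 M |
| gas | 52 mM (held) | 52 mM (held) | 52 mM (held) | 52 mM (held) | 52 mM (held) | 52 mM (held) | 52 mM (held) |
| catalyst | 4.4 mM | 66 mM | 3.0 mM | 6.0 mM | 12 mM | 25 mM | 50 mM |
| remark | run made earlier | run made earlier |  |  |  |  |  |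
| time |  |  | 30 min | 30 min | 30 min | 30 min | 30 min |

- Monday's (time / min: left-handed product / %, right-handed product / %): 1.50: 0, 0; 3.00: 1.3, 0.5; 6.00: 3.3, 1.3; 12.0: 6.1, 2.3; 20.0: 10.9, 4.0
- Saturday's (time / min: left-handed product / %, right-handed product / %): 4.00: 9.9, 3.2; 8.00: 19.4, 7.8; 12.0: 27.2, 12.2; 15.0: 32.8, 15.6; 20.0: 40.2, 20.9

(readings scatter by 0.3 percentage points)

- catalyst is single-handed; left-handed substrate and right-handed substrate are mirror images of each other, charged as a racemate, each of them at the stated concentration
- at the start none of the gas is in solution
- an excess is the difference of the two amounts in percent of their sum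
- "hardly changes" means that all values lie within two and a half points (for a concentration: within two and a half percent of the largest)

* excess of left-handed product over right-handed product at the end for red, green, violet, grey, blue, in this order
* how that number moves from the first to the last of them (falls, then rises / rises, then falls / falls all the way / rises all the way / hardly changes)

**One number.** If each substrate decays in proportion to itself on a common clock, the ratio of ln(fraction left) for the left-handed substrate to that for the right-handed one is constant: the selectivity factor s. Saturday's readings give 2.81 at 12.0 min and 3.01 at 20.0 min. Monday's give 2.95 at 20.0 min, between them. The middle of these readings, s = 2.91, says how many times faster the left-handed substrate goes, within the scatter of the readings.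

Is s enough? No: the earliest product would carry an excess of 48.8%, yet at 20.0 min Monday shows 46.3% and Saturday 31.6%. The clock is needed too: with θ = −ln(fraction of left-handed substrate left), the excess is (e^(−θ/s) − e^(−θ))/(2 − e^(−θ) − e^(−θ/s)), which at fixed s falls as θ grows.

**The clock.** θ climbs 0.0129 min⁻¹ on Monday and 0.113 min⁻¹ late on Saturday. Per unit of catalyst, Monday's is 1.72 times faster, which reads as less gas in solution, G, on Saturday. Uptake there is 25.4 mM min⁻¹ against Monday's 7.71 mM min⁻¹. Setting uptake equal to a supply a(csat − G) in both flasks, with csat = 52 mM the held level of the gas and a a transfer constant, gives the estimates a = 0.960 min⁻¹ and Monday's G = 44.0 mM.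

For red, a solution held at 52 mM from the start would give θ* = 0.312. The gas balance, with G at the end roughly put at csat, corrects it to about θ = θ*(1 − (U + csat)/(a·csat·t)), with U the substrate used by the time t. Going round gives 0.263, 0.268, 0.268, so red's excess is 45.5%. At 20.0 min Saturday's θ of 1.63 stands above Monday's 0.246, so the row should fall with catalyst.

**Forecast.** The forecast reads 45.3%, 42.7%, 38.3%, 31.5%, 22.9%, falls all the way: “The excess falls steadily, because selectivity is fixed and conversion rises”.

**Result.** The flasks give 45.4%, 42.7%, 38.5%, 31.9%, 23.5%, falls all the way.

    gas ⇌ partner, rate k1*(csat - [partner]) (kL = 0.947 min⁻¹)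
    partner + catalyst + left-handed substrate → catalyst + left-handed product (k = 64.1 M⁻² min⁻¹)
    partner + catalyst + right-handed substrate → catalyst + right-handed product (k = 22.2 M⁻² min⁻¹)

The gas in solution is the partner, and red ends with 0.0468 M of it and 77% of its charged left-handed substrate. Through s, that stands for 91.4% of its right-handed substrate. Blue keeps 9.2% of its charged left-handed substrate, unbound, which through s stands for 44.0% of the right-handed one, and the flask holds 44%.

(The earlier runs and the new flask were computed for an exercise, noise included.)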